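**Plan**

- Retrosynthesis: a trimethylsilyl group is put back on C2 of each indole. Both indoles are then opened at N1–C2 and C3–C3a, giving a pyrrole with silyl-capped alkynes at C3 and C4 plus two molecules of 2-iodoaniline. The two pyrrole–alkyne bonds are cut to a 3,4-diiodopyrrole, and the iodines and the C5 acetyl group are removed to reach methyl pyrrole-2-carboxylate.
- Enabling feature: each indole is attached to pyrrole C3 or C4 through its own C3 and has a free C2. The alkyne carbon bonded to the pyrrole can therefore become indole C3, while the silyl-bearing carbon becomes indole C2.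
- Forward order: the pyrrole ring is bought. It receives the C5 acetyl group, then two iodines, then two alkynes. Both indole five-membered rings are closed in one palladium-catalysed operation, and the two silyl groups are finally exchanged for hydrogen.
- Stereochemistry: the target has no stereocentre and no double-bond geometry, so nothing has to be set. The crowded bis(silylindole) may exist as rotamers, which merge on desilylation.

Key step: step 4

Remark on the chemistry: the pyrrole N–H is carried unprotected throughout, on the assumption that the weak bases used (Et3N, Na2CO3) make protection unnecessary. Where a reaction runs twice on one molecule, both half-reacted compounds are listed as in-flask intermediates; either one leads to the same product.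

**Route**

Step 1
Reactants: 1 methyl 1H-pyrrole-2-carboxylate
Product: 3 methyl 5-acetyl-1H-pyrrole-2-carboxylate, via pyrrolyl iminium salt 2 (not isolated)
Conditions: N,N-dimethylacetamide (1.5 equiv), POCl3 (1.3 equiv), ClCH2CH2Cl, 0 °C to reflux; then aq. NaOAc, reflux
Reagents that add atoms: N,N-dimethylacetamide, CC(=O)N(C)C; water, O
Why: Vilsmeier–Haack acylation, in which the chloroiminium ion made from the amide and POCl3 attacks the free α-position C5 (the site this type of electrophile prefers on pyrrole-2-carboxylates) and hydrolysis of the iminium salt gives the ketone, any C4 isomer being removed by chromatography or crystallisation.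

Step 2
Reactants: 3 methyl 5-acetyl-1H-pyrrole-2-carboxylate
Product: 6 methyl 5-acetyl-3,4-diiodo-1H-pyrrole-2-carboxylate, via 3-iodo monoiodide 4 (not isolated), via 4-iodo monoiodide 5 (not isolated)
Conditions: NIS (2.4 equiv), TFA (cat.), MeCN, 0 °C to 50 °C, dark
Reagents that add atoms: N-iodosuccinimide, O=C1CCC(=O)N1I
Why: Electrophilic aromatic iodination, for which C3 and C4 are the only free ring positions and the pyrrole remains nucleophilic enough toward acid-activated NIS despite its two acyl groups, so ring substitution should outpace enol iodination of the acetyl methyl group.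

Step 3
Reactants: 6 methyl 5-acetyl-3,4-diiodo-1H-pyrrole-2-carboxylate; 7 trimethylsilylacetylene
Product: 10 methyl 5-acetyl-3,4-bis[(trimethylsilyl)ethynyl]-1H-pyrrole-2-carboxylate, via 3-alkynyl 4-iodide 8 (not isolated), via 4-alkynyl 3-iodide 9 (not isolated)
Conditions: 7 (4 equiv), PdCl2(PPh3)2 (5 mol %), CuI (10 mol %), Et3N, THF, 55 °C, degassed
Reagents that add atoms: none
Why: Twofold Sonogashira coupling, in which both C–I bonds on the electron-poor ring add readily to zerovalent palladium and the copper acetylide of 7 transfers the alkynyl group, the silyl cap blocking any further reaction at the alkyne terminus.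

Step 4
Reactants: 10 methyl 5-acetyl-3,4-bis[(trimethylsilyl)ethynyl]-1H-pyrrole-2-carboxylate; 11 2-iodoaniline
Product: 14 methyl 5-acetyl-3,4-bis[2-(trimethylsilyl)-1H-indol-3-yl]-1H-pyrrole-2-carboxylate, via C3 monoindole 12 (not isolated), via C4 monoindole 13 (not isolated)
Conditions: 11 (3 equiv), Pd(OAc)2 (10 mol %), LiCl (2 equiv), Na2CO3 (5 equiv), dry DMF, 100 °C
Reagents that add atoms: none
Why: Pd(OAc)2 is reduced in the flask to zerovalent palladium, which inserts into the C–I bond of 11; the arylpalladium halide adds syn across one alkyne of 10 (aryl carbon to the pyrrole-bound alkyne carbon, palladium to the silyl-bearing carbon), the neighbouring NH2 group displaces halide from palladium, and C–N reductive elimination releases the indole and the catalyst, after which the same cycle runs on the second alkyne. The closest known reaction is the Larock heteroannulation of 2-iodoaniline with aryl(trialkylsilyl)alkynes, which gives 3-aryl-2-silylindoles. Each indole five-membered ring is closed by N1–C2 bond formation through reductive elimination from a six-membered azapalladacycle, after the C3–C3a bond has been made intermolecularly by carbopalladation. No stereocentre is formed; hindered rotation about the two pyrrole–indole bonds may give rotamers of 14, all of which lead to the same compound in step 5. Two selectivities are needed: the regiochemistry of insertion, secured by the trimethylsilyl group, which takes the position next to palladium because the long C–Pd bond tolerates it better than the short new C–C bond, and so ends at C2; and capture of the vinylpalladium species by nitrogen before it adds to the neighbouring alkyne, secured by the amine held on the same aryl group and by the wide angle between C3 and C4 substituents on a five-membered ring, which would make the competing closure to a fused fulvene strained.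

Step 5
Reactants: 14 methyl 5-acetyl-3,4-bis[2-(trimethylsilyl)-1H-indol-3-yl]-1H-pyrrole-2-carboxylate
Product: 15 methyl 5-acetyl-3,4-di(1H-indol-3-yl)-1H-pyrrole-2-carboxylate
Conditions: TFA, CH2Cl2, 0 °C to rt, then evaporation
Reagents that add atoms: none
Why: Protodesilylation by ipso substitution, in which protonation at the silicon-bearing indole C2 gives a cation stabilised by the β-silicon and loss of the silyl group to trifluoroacetate restores the indole, while the ester, the ketone and the N–H groups are inert to the acid.

**Compound list**

1 | methyl 1H-pyrrole-2-carboxylate | COC(=O)c1ccc[nH]1 | starting material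
2 | methyl 5-[1-(dimethyliminio)ethyl]-1H-pyrrole-2-carboxylate dichlorophosphate | COC(=O)c1ccc(C(C)=[N+](C)C)[nH]1.[O-]P(=O)(Cl)Cl | intermediate (not isolated)
3 | methyl 5-acetyl-1H-pyrrole-2-carboxylate | COC(=O)c1ccc(C(C)=O)[nH]1 | intermediate
4 | methyl 5-acetyl-3-iodo-1H-pyrrole-2-carboxylate | COC(=O)c1[nH]c(C(C)=O)cc1I | intermediate (not isolated)
5 | methyl 5-acetyl-4-iodo-1H-pyrrole-2-carboxylate | COC(=O)c1cc(I)c(C(C)=O)[nH]1 | intermediate (not isolated)
6 | methyl 5-acetyl-3,4-diiodo-1H-pyrrole-2-carboxylate | COC(=O)c1[nH]c(C(C)=O)c(I)c1I | intermediate
7 | trimethylsilylacetylene | C#C[Si](C)(C)C | starting material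
8 | methyl 5-acetyl-4-iodo-3-[(trimethylsilyl)ethynyl]-1H-pyrrole-2-carboxylate | COC(=O)c1[nH]c(C(C)=O)c(I)c1C#C[Si](C)(C)C | intermediate (not isolated)
9 | methyl 5-acetyl-3-iodo-4-[(trimethylsilyl)ethynyl]-1H-pyrrole-2-carboxylate | COC(=O)c1[nH]c(C(C)=O)c(C#C[Si](C)(C)C)c1I | intermediate (not isolated)
10 | methyl 5-acetyl-3,4-bis[(trimethylsilyl)ethynyl]-1H-pyrrole-2-carboxylate | COC(=O)c1[nH]c(C(C)=O)c(C#C[Si](C)(C)C)c1C#C[Si](C)(C)C | intermediate
11 | 2-iodoaniline | Nc1ccccc1I | starting material
12 | methyl 5-acetyl-4-[(trimethylsilyl)ethynyl]-3-[2-(trimethylsilyl)-1H-indol-3-yl]-1H-pyrrole-2-carboxylate | COC(=O)c1[nH]c(C(C)=O)c(C#C[Si](C)(C)C)c1-c1c([Si](C)(C)C)[nH]c2ccccc12 | intermediate (not isolated)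
13 | methyl 5-acetyl-3-[(trimethylsilyl)ethynyl]-4-[2-(trimethylsilyl)-1H-indol-3-yl]-1H-pyrrole-2-carboxylate | COC(=O)c1[nH]c(C(C)=O)c(-c2c([Si](C)(C)C)[nH]c3ccccc23)c1C#C[Si](C)(C)C | intermediate (not isolated)
14 | methyl 5-acetyl-3,4-bis[2-(trimethylsilyl)-1H-indol-3-yl]-1H-pyrrole-2-carboxylate | COC(=O)c1[nH]c(C(C)=O)c(-c2c([Si](C)(C)C)[nH]c3ccccc23)c1-c1c([Si](C)(C)C)[nH]c2ccccc12 | intermediate
15 | methyl 5-acetyl-3,4-di(1H-indol-3-yl)-1H-pyrrole-2-carboxylate | COC(=O)c1[nH]c(C(C)=O)c(-c2c[nH]c3ccccc23)c1-c1c[nH]c2ccccc12 | target

**Step count and risks**

Total steps: 5. Longest linear sequence: 5 steps (1 → 3 → 6 → 10 → 14 → 15).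

Steps most likely to fail, riskiest first:

1. Step 4. The vinylpalladium species formed on the first alkyne may add to the neighbouring alkyne before nitrogen captures it. The carbonate base may strip the alkynyl silyl groups before annulation. The second annulation may stall against the crowding of the first 2-silylindole. The aniline may condense with the acetyl group. The fallback gives up the alkyne annulation and joins preformed indoles to the pyrrole; it sets out from 6 and returns at 15. A twofold Suzuki–Miyaura coupling of 6 with commercial 1-(tert-butoxycarbonyl)indole-3-boronic acid pinacol ester (Pd(PPh3)4, K3PO4, dioxane/water, 90 °C) should give methyl 5-acetyl-3,4-bis[1-(tert-butoxycarbonyl)-1H-indol-3-yl]-1H-pyrrole-2-carboxylate F1. TFA in CH2Cl2 at room temperature should then remove both carbamates and deliver 15.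

2. Step 3. Deprotonation of the acidic pyrrole N–H by the amine may slow oxidative addition at the now electron-rich ring, so the second coupling stalls. Oxidative dimerisation of the copper acetylide may consume 7, and reductive loss of iodine may compete. The fallback replaces the copper acetylide and amine base by a neutral tin reagent; it sets out from 6 and returns at 10. A Stille coupling of 6 with commercial tributyl[(trimethylsilyl)ethynyl]stannane (Pd(PPh3)4, dioxane, 90 °C, no base, no copper) should give 10 directly, so no new compound arises (F0).

3. Step 1. Attack of the hindered acetamide-derived chloroiminium ion on the ester-deactivated pyrrole may be sluggish. The reagent may self-condense on heating, and the preference for C5 over C4 may be incomplete. The fallback builds the acetyl group in two stages from a formyl group, whose introduction is more reliably C5-selective; it sets out from 1 and returns at 3. Vilsmeier–Haack formylation of 1 (DMF, POCl3, ClCH2CH2Cl; then aq. NaOAc) should pass through methyl 5-[(dimethyliminio)methyl]-1H-pyrrole-2-carboxylate dichlorophosphate F2 to methyl 5-formyl-1H-pyrrole-2-carboxylate F3. Addition of MeMgBr (2.2 equiv, THF, −78 °C to 0 °C) should give racemic methyl 5-(1-hydroxyethyl)-1H-pyrrole-2-carboxylate F4; the first equivalent removes the N–H proton and the resulting pyrrolide shields the ester. Oxidation of the pyrrolic carbinol with MnO2 (CH2Cl2, rt) should return 3.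

**Further compounds**

F1 | step 4 | methyl 5-acetyl-3,4-bis[1-(tert-butoxycarbonyl)-1H-indol-3-yl]-1H-pyrrole-2-carboxylate | COC(=O)c1[nH]c(C(C)=O)c(-c2cn(C(=O)OC(C)(C)C)c3ccccc23)c1-c1cn(C(=O)OC(C)(C)C)c2ccccc12
F0 | step 3 | none | none
F2 | step 1 | methyl 5-[(dimethyliminio)methyl]-1H-pyrrole-2-carboxylate dichlorophosphate | COC(=O)c1ccc(C=[N+](C)C)[nH]1.[O-]P(=O)(Cl)Cl
F3 | step 1 | methyl 5-formyl-1H-pyrrole-2-carboxylate | COC(=O)c1ccc(C=O)[nH]1
F4 | step 1 | methyl 5-(1-hydroxyethyl)-1H-pyrrole-2-carboxylate (racemic) | COC(=O)c1ccc(C(C)O)[nH]1
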